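The macrocycle is opened at the diaryl ether bond between the ring D oxygen and C4 of ring A. This carbon lies para to the ring A hydroxyl (C1) and ortho to the ethano bridge to ring B (C3), the carbon of highest spin density in a 3-alkylphenoxyl radical, and ring D offers a phenolic oxygen. One anodic dehydrogenative C–O coupling therefore forms the last aryl ether and the 18-membered ring together. Its precursor is the open A–B–O–C–D bis(bibenzyl) with free phenols on rings A and D, a benzyl ether on ring C and a chlorine blocking the carbon para to the ring D hydroxyl; a single hydrogenolysis then removes both auxiliaries.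

Key step: step 9

Remarks on the chemistry
- Ring labels:
  - Ring A is the trisubstituted ring with OH para to its ether oxygen.
  - Ring B is the para-phenylene.
  - Ring C is the ring with OH ortho to its ether oxygen.
  - Ring D is the meta-phenylene.
- Structure check: the target is C28H24O4, with two free hydroxyls (rings A and C), two diaryl ethers, 18 macrocycle atoms (2+2+4+1+3+2+3+1) and no stereocentre.
- Assumption: both olefinations give E/Z mixtures. Both double bonds are saturated later, so the stilbene SMILES carry no alkene descriptors.
- Blocking group: chlorine is preferred to bromine.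
  - para-Bromophenolates are known to undergo oxidatively started C–O condensation with loss of bromide. That would open the reverse coupling direction, and the released bromide is itself oxidised at the anode.
  - The C–Cl bond is stronger and chloride leaves less readily.
  - An aryl chloride is also safer at the cathode of an undivided cell.
- Ring C carries benzyl rather than methyl, so one hydrogenolysis removes protecting and blocking group together.
- The ring A and ring D phenols are carried unprotected, with one extra equivalent of base or hydride where needed. This saves two protections and one deprotection.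

Step 1
Reactants: 1 2-chloro-5-hydroxybenzaldehyde
Product: 2 4-chloro-3-(hydroxymethyl)phenol
Conditions: NaBH4, MeOH, 0 °C; then 1 M HCl
Reagents that add atoms: none
Why: Borohydride reduction of an aryl aldehyde, to which the phenol and the aryl chloride are inert.

Step 2
Reactants: 2 4-chloro-3-(hydroxymethyl)phenol
Product: 3 (2-chloro-5-hydroxybenzyl)triphenylphosphonium bromide
Conditions: PPh3·HBr, MeCN, reflux
Reagents that add atoms: triphenylphosphine hydrobromide, SMILES [Br-].[PH+](c1ccccc1)(c1ccccc1)c1ccccc1
Why: Acid-promoted substitution of a benzylic alcohol by PPh3·HBr gives the phosphonium salt directly, tolerates the free phenol and saves a separate bromination.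

Step 3
Reactants: 4 3-hydroxybenzyl alcohol
Product: 5 (3-hydroxybenzyl)triphenylphosphonium bromide
Conditions: PPh3·HBr, MeCN, reflux
Reagents that add atoms: triphenylphosphine hydrobromide, SMILES [Br-].[PH+](c1ccccc1)(c1ccccc1)c1ccccc1
Why: The same direct alcohol-to-phosphonium conversion as in step 2, here on the unhalogenated ring A unit.

Step 4
Reactants: 6 4-(benzyloxy)-3-hydroxybenzaldehyde; 7 4-fluorobenzonitrile
Product: 8 4-[2-(benzyloxy)-5-formylphenoxy]benzonitrile
Conditions: K2CO3, DMF, 120 °C
Reagents that add atoms: none
Why: Nucleophilic aromatic substitution (SNAr) in which the phenoxide of 6 displaces fluoride para to the activating nitrile through a Meisenheimer adduct, the nitrile then serving as a masked aldehyde that keeps the two olefination sites distinct.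

Step 5
Reactants: 3 (2-chloro-5-hydroxybenzyl)triphenylphosphonium bromide; 8 4-[2-(benzyloxy)-5-formylphenoxy]benzonitrile
Product: 10 4-{2-(benzyloxy)-5-[2-(2-chloro-5-hydroxyphenyl)ethenyl]phenoxy}benzonitrile (E/Z mixture), via phenoxide ylide 9 (not isolated)
Conditions: 3 (1.15 equiv), KOtBu (2.3 equiv), THF, 0 °C; then 8, 0 °C to rt; then 1 M HCl
Reagents that add atoms: none
Why: Wittig olefination in which two equivalents of base per salt give the phenoxide ylide 9, a semi-stabilised benzylic ylide that attacks the aldehyde of 8 and leaves the nitrile alone.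

Step 6
Reactants: 10 4-{2-(benzyloxy)-5-[2-(2-chloro-5-hydroxyphenyl)ethenyl]phenoxy}benzonitrile
Product: 12 4-{2-(benzyloxy)-5-[2-(2-chloro-5-hydroxyphenyl)ethenyl]phenoxy}benzaldehyde (E/Z mixture), via iminoalane 11 (not isolated)
Conditions: iBu2AlH (2.5 equiv), CH2Cl2, −78 to 0 °C; then 1 M HCl
Reagents that add atoms: water, SMILES O
Why: Partial nitrile reduction in which one equivalent of iBu2AlH is consumed by the phenol and a second delivers a single hydride to give the stable iminoalane 11, which becomes the aldehyde only on acidic hydrolysis, while alkene, aryl chloride and benzyl ether are inert.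

Step 7
Reactants: 12 4-{2-(benzyloxy)-5-[2-(2-chloro-5-hydroxyphenyl)ethenyl]phenoxy}benzaldehyde; 5 (3-hydroxybenzyl)triphenylphosphonium bromide
Product: 14 4-chloro-3-{2-[4-(benzyloxy)-3-{4-[2-(3-hydroxyphenyl)ethenyl]phenoxy}phenyl]ethenyl}phenol (E/Z mixture at both alkenes), via phenoxide ylide 13 (not isolated)
Conditions: 5 (1.3 equiv), KOtBu (3.8 equiv), THF, 0 °C; then 12, 0 °C to rt; then 1 M HCl
Reagents that add atoms: none
Why: A second Wittig olefination, with enough base to ionise both phenols as well as to form ylide 13, on a non-enolisable aldehyde whose remote phenoxide is not conjugated with the carbonyl group.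

Step 8
Reactants: 14 4-chloro-3-{2-[4-(benzyloxy)-3-{4-[2-(3-hydroxyphenyl)ethenyl]phenoxy}phenyl]ethenyl}phenol
Product: 15 4-chloro-3-{2-[4-(benzyloxy)-3-{4-[2-(3-hydroxyphenyl)ethyl]phenoxy}phenyl]ethyl}phenol (open-chain seco diphenol)
Conditions: TsNHNH2 (excess), NaOAc, THF–H2O, reflux
Reagents that add atoms: none
Why: Diimide reduction, in which HN=NH released from TsNHNH2 transfers two hydrogens concertedly to each stilbene double bond and cannot touch the aryl chloride or the benzyl ether that hydrogenation over palladium would endanger.

Step 9
Reactants: 15 4-chloro-3-{2-[4-(benzyloxy)-3-{4-[2-(3-hydroxyphenyl)ethyl]phenoxy}phenyl]ethyl}phenol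
Product: 17 18-membered macrocycle (ring A 4-aryloxyphenol; ring C benzyl ether; ring D chlorine para to the new ether oxygen), via macrocyclic dienone 16 (not isolated)
Conditions: carbon-felt anode, Pt cathode, undivided flow cell (single pass), Bu4NOAc (0.05 M), MeCN, 15 at 1 mM, anode held just past the first phenol wave (set by voltammetry), about 1.5 F/mol, rt, Ar; unreacted 15 recycled
Reagents that add atoms: none
Why: Proposed new method: acetate-assisted proton-coupled electron transfer at a low anode potential should turn both terminal phenols of 15 into phenoxyl radicals, the ring D oxygen then combines with C4 of ring A (para to its oxygen, the carbon of highest spin density) to give dienone 16, and base-mediated enolisation restores ring A as a 4-aryloxyphenol while the two protons leave as H2 at the cathode. The closest known reaction types are the anodic and Tl(NO3)3-mediated couplings of halogenated phenols to diaryl ethers, the anodic growth of poly(phenylene oxide) chains from phenolates and the biogenetic-type C–O phenol coupling, none of which has been shown for a para C–H/O–H macrocyclisation between two unlike monophenols. The one ring formed, the 18-membered macrocycle, closes end to end by intramolecular combination of the oxygen terminus with the sp2 carbon terminus of the same chain. No stereocentre is created in 17, since the only sp3 carbon formed (C4 in 16) is flattened again on enolisation. The step needs the ring D oxygen to ring A C4 direction over the mirror-image ring A oxygen to ring D carbon mode: the chlorine occupies the para carbon of ring D, an ipso adduct there cannot enolise and should dissociate again because chloride and chlorine atoms leave far less readily than their bromine counterparts, and rings B and C oxidise roughly a volt higher and stay out of play. C–O is favoured over C–C union by the aprotic medium and the non-coordinating Bu4N cation that leave the oxygen unencumbered, while millimolar dilution, a single pass through the cell and a charge kept below the theoretical 2 F/mol are what restrain oligomer formation and further oxidation of the more electron-rich product.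

Step 10
Reactants: 17 18-membered macrocycle (ring C benzyl ether; ring D chlorine)
Product: 18 target CNP0135015.0
Conditions: H2 (3 bar), 10% Pd/C, NaOAc, MeOH–THF, rt
Reagents that add atoms: none
Why: Heterogeneous palladium-catalysed hydrogenolysis cleaves the benzylic C–O bond and the aryl C–Cl bond in one operation, NaOAc taking up the HCl that would slow the catalyst, while diaryl ethers and phenols are inert.

Compound list
1 | 2-chloro-5-hydroxybenzaldehyde | O=Cc1cc(O)ccc1Cl | starting material
2 | 4-chloro-3-(hydroxymethyl)phenol | OCc1cc(O)ccc1Cl | intermediate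
3 | (2-chloro-5-hydroxybenzyl)triphenylphosphonium bromide | [Br-].Oc1ccc(Cl)c(C[P+](c2ccccc2)(c2ccccc2)c2ccccc2)c1 | intermediate
4 | 3-hydroxybenzyl alcohol | OCc1cccc(O)c1 | starting material
5 | (3-hydroxybenzyl)triphenylphosphonium bromide | [Br-].Oc1cccc(C[P+](c2ccccc2)(c2ccccc2)c2ccccc2)c1 | intermediate
6 | 4-(benzyloxy)-3-hydroxybenzaldehyde | O=Cc1ccc(OCc2ccccc2)c(O)c1 | starting material
7 | 4-fluorobenzonitrile | N#Cc1ccc(F)cc1 | starting material
8 | 4-[2-(benzyloxy)-5-formylphenoxy]benzonitrile | N#Cc1ccc(cc1)Oc1cc(C=O)ccc1OCc1ccccc1 | intermediate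
9 | potassium 4-chloro-3-[(triphenylphosphoranylidene)methyl]phenoxide (ylide, not isolated) | [K+].[O-]c1ccc(Cl)c(C=P(c2ccccc2)(c2ccccc2)c2ccccc2)c1 | intermediate
10 | 4-{2-(benzyloxy)-5-[2-(2-chloro-5-hydroxyphenyl)ethenyl]phenoxy}benzonitrile, E/Z mixture | N#Cc1ccc(cc1)Oc1cc(C=Cc2cc(O)ccc2Cl)ccc1OCc1ccccc1 | intermediate
11 | N-(diisobutylaluminio)aldimine of 12 with the ring D oxygen as diisobutylaluminium phenoxide (not isolated) | CC(C)C[Al](CC(C)C)N=Cc1ccc(cc1)Oc1cc(C=Cc2cc(O[Al](CC(C)C)CC(C)C)ccc2Cl)ccc1OCc1ccccc1 | intermediate
12 | 4-{2-(benzyloxy)-5-[2-(2-chloro-5-hydroxyphenyl)ethenyl]phenoxy}benzaldehyde, E/Z mixture | O=Cc1ccc(cc1)Oc1cc(C=Cc2cc(O)ccc2Cl)ccc1OCc1ccccc1 | intermediate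
13 | potassium 3-[(triphenylphosphoranylidene)methyl]phenoxide (ylide, not isolated) | [K+].[O-]c1cccc(C=P(c2ccccc2)(c2ccccc2)c2ccccc2)c1 | intermediate
14 | 4-chloro-3-{2-[4-(benzyloxy)-3-{4-[2-(3-hydroxyphenyl)ethenyl]phenoxy}phenyl]ethenyl}phenol, E/Z mixture at both alkenes | Oc1cccc(c1)C=Cc1ccc(cc1)Oc1cc(C=Cc2cc(O)ccc2Cl)ccc1OCc1ccccc1 | intermediate
15 | 4-chloro-3-{2-[4-(benzyloxy)-3-{4-[2-(3-hydroxyphenyl)ethyl]phenoxy}phenyl]ethyl}phenol (seco diphenol) | Oc1cccc(c1)CCc1ccc(cc1)Oc1cc(ccc1OCc1ccccc1)CCc1cc(O)ccc1Cl | intermediate
16 | macrocyclic 4-aryloxycyclohexa-2,5-dienone (ring A as dienone, C4 bearing H and the ring D oxygen; racemic, transient, not isolated) | O=C1C=CC2C(=C1)CCc1ccc(cc1)Oc1cc(ccc1OCc1ccccc1)CCc1cc(ccc1Cl)O2 | intermediate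
17 | macrocycle with free ring A hydroxyl, ring C benzyl ether and ring D chlorine para to the new ether oxygen | Oc1ccc2c(c1)CCc1ccc(cc1)Oc1cc(ccc1OCc1ccccc1)CCc1cc(ccc1Cl)O2 | intermediate
18 | CNP0135015.0, macrocyclic bis(bibenzyl) diphenol (achiral) | Oc1ccc2c(c1)CCc1ccc(cc1)Oc1cc(ccc1O)CCc1cccc(c1)O2 | target

Total step count: 10.
Longest linear sequence: 8 steps (1, 2, 5, 6, 7, 8, 9, 10).

Steps most likely to fail

1. Step 9. Several processes may compete with the wanted closure:
   - carbon–carbon union of the two radicals;
   - coupling of the ring A oxygen onto ring D;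
   - chain growth between molecules;
   - film formation on the anode;
   - further oxidation of the more easily oxidised product.

   Fallback (known chemistry: intramolecular Ullmann diaryl ether synthesis), setting out from 12 and coming back at 18. Commercial 5-(benzyloxy)-2-bromobenzaldehyde is reduced with NaBH4 to [5-(benzyloxy)-2-bromophenyl]methanol F1. PPh3·HBr in refluxing MeCN converts this into [5-(benzyloxy)-2-bromobenzyl]triphenylphosphonium bromide F2. Wittig reaction of F2 with 12 (KOtBu, THF) gives the bromo bis-stilbene F3, and diimide (TsNHNH2, NaOAc) saturates it to the bromo seco phenol F4. CuI, N,N-dimethylglycine and Cs2CO3 in dioxane at about 100 °C under syringe-pump dilution then join the ring D phenoxide to the ring A carbon bearing bromine. The aryl chloride is inert to copper under these conditions, so this gives the dibenzyl chloro macrocycle F5. The conditions of step 10 strip both benzyl groups and the chlorine to give 18.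

2. Step 7. The acidic phenol of the aldehyde partner may quench part of the ylide, and poorly soluble potassium phenoxides may precipitate and stall the olefination.

   Fallback (silyl-protected partners), setting out from 12 and 5 and coming back at 14. Compound 12 is silylated (TBSCl, imidazole, DMF) to the silyl ether aldehyde F6. Compound 5 is silylated in the same way to [3-(tert-butyldimethylsilyloxy)benzyl]triphenylphosphonium bromide F7. With no acidic proton left, one equivalent of NaN(SiMe3)2 in THF at −78 to 0 °C forms the ylide, which with F6 gives the bis-silyl bis-stilbene F8. Bu4NF in THF then removes both silyl groups to give 14.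

3. Step 10. Hydrodechlorination may stay incomplete through chloride poisoning of the catalyst surface after the faster debenzylation.

   Fallback (the two cleavages are separated and the chlorine is removed homogeneously), setting out from 17 and coming back at 18. Transfer hydrodechlorination with (IPr)Pd(allyl)Cl, NaOtBu and 2-propanol at 60 °C uses isopropoxide as the hydride source and gives the dechlorinated benzyl ether macrocycle F9. Plain hydrogenolysis (H2, Pd/C, EtOAc–MeOH) then gives 18.

Further compounds
F1 | step 9 | [5-(benzyloxy)-2-bromophenyl]methanol | OCc1cc(OCc2ccccc2)ccc1Br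
F2 | step 9 | [5-(benzyloxy)-2-bromobenzyl]triphenylphosphonium bromide | [Br-].Brc1ccc(OCc2ccccc2)cc1C[P+](c1ccccc1)(c1ccccc1)c1ccccc1
F3 | step 9 | bromo bis-stilbene (ring A Br para to OBn; ring D free OH; E/Z mixture) | Brc1ccc(OCc2ccccc2)cc1C=Cc1ccc(cc1)Oc1cc(C=Cc2cc(O)ccc2Cl)ccc1OCc1ccccc1
F4 | step 9 | bromo seco phenol (saturated bridges) | Brc1ccc(OCc2ccccc2)cc1CCc1ccc(cc1)Oc1cc(ccc1OCc1ccccc1)CCc1cc(O)ccc1Cl
F5 | step 9 | dibenzyl chloro macrocycle | c1ccccc1COc1ccc2c(c1)CCc1ccc(cc1)Oc1cc(ccc1OCc1ccccc1)CCc1cc(ccc1Cl)O2
F6 | step 7 | tert-butyldimethylsilyl ether of aldehyde 12 | O=Cc1ccc(cc1)Oc1cc(C=Cc2cc(O[Si](C)(C)C(C)(C)C)ccc2Cl)ccc1OCc1ccccc1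
F7 | step 7 | [3-(tert-butyldimethylsilyloxy)benzyl]triphenylphosphonium bromide | [Br-].CC(C)(C)[Si](C)(C)Oc1cccc(C[P+](c2ccccc2)(c2ccccc2)c2ccccc2)c1
F8 | step 7 | bis-silyl bis-stilbene (E/Z mixture) | CC(C)(C)[Si](C)(C)Oc1cccc(c1)C=Cc1ccc(cc1)Oc1cc(C=Cc2cc(O[Si](C)(C)C(C)(C)C)ccc2Cl)ccc1OCc1ccccc1
F9 | step 10 | dechlorinated benzyl ether macrocycle | Oc1ccc2c(c1)CCc1ccc(cc1)Oc1cc(ccc1OCc1ccccc1)CCc1cccc(c1)O2
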